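**Plan**
- Retrosynthesis: the three phenols are masked as allyl ethers, the C7–O benzoate bond is cut, C7 is taken back to a tert-butyl ester, and the tetrahydrofuran (O1, C2 aryl, C3, C4, C5) is cut at C2–C3 and C4–C5.
- Enabling feature: C2–O1–C5 is the carbonyl ylide of O-allylvanillin extended by one CH2, and C7–C3=C4=C6–aryl is a 4-arylallenoate whose remote C4=C6 bond survives as the benzylidene.
- Forward: O-allylvanillin is divided into the α-chloro (silylmethyl) ether and, via an aryl alkyne and a 3-alkynoate, the allenoate; their [3+2] union forms the only new ring; reduction, acylation and deallylation finish.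
- Stereochemistry: the (S) allene axis comes from an enantioselective guanidine-catalysed 1,3-proton shift; ylide approach anti to the C6 aryl turns the axis into C3 and the E alkene; C2 follows as trans from the exo approach.

Key step: step 7

Assumption: whichever antipode of the bicyclic guanidine delivers the (S) allene is taken; the sense of induction is to be established from the optical rotation.

Step 1
Reactants: 1 vanillin; 2 allyl bromide
Product: 3 4-(allyloxy)-3-methoxybenzaldehyde
Conditions: K2CO3, DMF, rt to 50 °C
Reagents that add atoms: none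
Why: Williamson etherification of the phenoxide, which leaves the aldehyde untouched and installs a phenol mask that tolerates fluoride, hydride and carbodiimide.

Step 2
Reactants: 3 4-(allyloxy)-3-methoxybenzaldehyde; 4 (trimethylsilyl)methanol (2.2 equiv)
Product: 5 1-(allyloxy)-4-{bis[(trimethylsilyl)methoxy]methyl}-2-methoxybenzene
Conditions: p-TsOH·H2O (cat.), toluene, Dean–Stark, reflux; Et3N quench
Reagents that add atoms: none
Why: Acid-catalysed acetalisation driven by azeotropic removal of water; the allyl aryl ether and the C–Si bonds are inert to catalytic sulfonic acid.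

Step 3
Reactants: 5 1-(allyloxy)-4-{bis[(trimethylsilyl)methoxy]methyl}-2-methoxybenzene
Product: 6 1-(allyloxy)-4-{chloro[(trimethylsilyl)methoxy]methyl}-2-methoxybenzene (racemic)
Conditions: AcCl (1.05 equiv), CH2Cl2, 0 °C to rt; volatiles removed in vacuo, crude used at once
Reagents that add atoms: acetyl chloride, CC(=O)Cl (supplies Cl)
Why: Acetal–acyl chloride exchange, the standard entry to α-chlorobenzyl ethers: acylation of one acetal oxygen expels the ester and chloride captures the aryl-stabilised oxocarbenium ion; the racemic C–Cl centre is destroyed in step 7.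

Step 4
Reactants: 3 4-(allyloxy)-3-methoxybenzaldehyde; 7 dimethyl (1-diazo-2-oxopropyl)phosphonate
Product: 8 1-(allyloxy)-4-ethynyl-2-methoxybenzene
Conditions: K2CO3, MeOH, 0 °C to rt
Reagents that add atoms: none
Why: Ohira–Bestmann (Seyferth–Gilbert) homologation: methanolysis of 7 releases the diazomethylphosphonate anion, which olefinates the aldehyde and, after loss of N2 and a 1,2-hydrogen shift, gives the terminal alkyne under conditions harmless to the allyl ether.

Step 5
Reactants: 8 1-(allyloxy)-4-ethynyl-2-methoxybenzene; 9 tert-butyl diazoacetate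
Product: 10 tert-butyl 4-[4-(allyloxy)-3-methoxyphenyl]but-3-ynoate
Conditions: CuI (5 mol%), MeCN, rt
Reagents that add atoms: none
Why: CuI-catalysed coupling of a terminal alkyne with a diazoacetate (carbene insertion into the monovalent copper acetylide, then protonation at the propargylic carbon) gives the 3-alkynoate without added base, so no racemic allene is formed prematurely.

Step 6
Reactants: 10 tert-butyl 4-[4-(allyloxy)-3-methoxyphenyl]but-3-ynoate
Product: 11 tert-butyl (S)-4-[4-(allyloxy)-3-methoxyphenyl]buta-2,3-dienoate
Conditions: trans-2,6-di-tert-butyl-2,3,5,6-tetrahydro-1H-imidazo[1,2-a]imidazole (5 mol%, the enantiomer that gives the drawn axis), hexane–toluene, −20 °C; filtered through silica and used fresh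
Reagents that add atoms: none
Why: Chiral-guanidine-catalysed enantioselective 1,3-prototropic isomerisation of tert-butyl 4-aryl-3-alkynoates: the guanidinium–carbanion ion pair is reprotonated on one face at the aryl-bearing carbon, which sets the (S) axis, and the non-polar medium at low temperature limits re-deprotonation.

Step 7
Reactants: 6 1-(allyloxy)-4-{chloro[(trimethylsilyl)methoxy]methyl}-2-methoxybenzene (2 equiv, added slowly); 11 tert-butyl (S)-4-[4-(allyloxy)-3-methoxyphenyl]buta-2,3-dienoate
Product: 13 tert-butyl (2R,3R,4E)-2-[4-(allyloxy)-3-methoxyphenyl]-4-[4-(allyloxy)-3-methoxybenzylidene]tetrahydrofuran-3-carboxylate, via carbonyl ylide 12 (not isolated)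
Conditions: CsF (3 equiv, dried), MeCN, 0 °C to rt
Reagents that add atoms: none
Why: Fluoride attacks silicon of 6 and chloride leaves (1,3-elimination through the aryl-stabilised oxocarbenium ion) to give the non-stabilised carbonyl ylide 12, which adds suprafacially across the ester-bearing C3=C4 bond of 11; the closest known reaction type is the [3+2] cycloaddition of fluoride-generated silylmethyl-ether carbonyl ylides with acrylates and allenes, whereas relay of an allene axis through it has not been tested. The tetrahydrofuran is closed by this intermolecular [3+2] cycloaddition, with C2–C3 and C4–C5 formed in one step from the three-atom dipole and the two-atom dipolarophile. The aryl on C6 lies over one face of the C3=C4 π bond, so the ylide should enter from the opposite face; with the (S) axis this gives (3R) in 13 (3S in the target once C7 is CH2O) and, as C4 rehybridises, places C3 cis to the C6 aryl, which is the E benzylidene. C2 is set by the approach mode: the ylide with its aryl pointing outward and the bulky tert-butyl ester exo should give the 2,3-trans (2R) product, and any cis isomer is to be removed by chromatography. The selectivities needed are regiochemical (the CH2 terminus, which carries the larger HOMO coefficient, bonds to the electrophilic central carbon C4 and the aryl-bearing terminus to C3), site (the ester-lowered α,β bond reacts, not the styrenyl bond) and facial (anti to the C6 aryl). The axis must also survive until reaction, for which sparingly soluble CsF, low temperature and an excess of slowly added 6 are chosen.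

Step 8
Reactants: 13 tert-butyl (2R,3R,4E)-2-[4-(allyloxy)-3-methoxyphenyl]-4-[4-(allyloxy)-3-methoxybenzylidene]tetrahydrofuran-3-carboxylate
Product: 14 {(2R,3S,4E)-2-[4-(allyloxy)-3-methoxyphenyl]-4-[4-(allyloxy)-3-methoxybenzylidene]tetrahydrofuran-3-yl}methanol
Conditions: LiAlH4, THF, −10 to 0 °C; aqueous NaOH work-up
Reagents that add atoms: none
Why: Hydride reduction of the ester to the primary alcohol, which removes the acidic C3–H next to a carbonyl; the cyclic ether, the alkene and the allyl ethers are inert, and C3 changes descriptor only through CIP priorities.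

Step 9
Reactants: 15 4-hydroxybenzoic acid; 2 allyl bromide (2.5 equiv)
Product: 17 4-(allyloxy)benzoic acid, via allyl 4-(allyloxy)benzoate 16 (not isolated)
Conditions: K2CO3, DMF, 50 °C; then NaOH, MeOH–H2O, 60 °C; aqueous HCl
Reagents that add atoms: sodium hydroxide, [Na+].[OH-] (supplies one carboxyl oxygen in the saponification)
Why: Double Williamson alkylation of phenoxide and carboxylate followed by saponification of the allyl ester in the same flask, which leaves only the phenol masked.

Step 10
Reactants: 14 {(2R,3S,4E)-2-[4-(allyloxy)-3-methoxyphenyl]-4-[4-(allyloxy)-3-methoxybenzylidene]tetrahydrofuran-3-yl}methanol; 17 4-(allyloxy)benzoic acid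
Product: 18 {(2R,3S,4E)-2-[4-(allyloxy)-3-methoxyphenyl]-4-[4-(allyloxy)-3-methoxybenzylidene]tetrahydrofuran-3-yl}methyl 4-(allyloxy)benzoate
Conditions: DCC, DMAP (cat.), CH2Cl2, 0 °C to rt
Reagents that add atoms: none
Why: Steglich esterification of an unhindered primary alcohol under neutral conditions that do not touch the benzylic ether or the stereocentres.

Step 11
Reactants: 18 {(2R,3S,4E)-2-[4-(allyloxy)-3-methoxyphenyl]-4-[4-(allyloxy)-3-methoxybenzylidene]tetrahydrofuran-3-yl}methyl 4-(allyloxy)benzoate
Product: 19 agastenol, {(2R,3S,4E)-2-(4-hydroxy-3-methoxyphenyl)-4-(4-hydroxy-3-methoxybenzylidene)tetrahydrofuran-3-yl}methyl 4-hydroxybenzoate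
Conditions: Pd(PPh3)4 (10 mol%), morpholine (10 equiv), THF, rt
Reagents that add atoms: none
Why: Tsuji–Trost deallylation: zerovalent palladium ionises the three allyl aryl ethers to π-allyl complexes that morpholine captures, while the homoallylic benzoate and the dialkyl ether O1–C5 (allylic but a far poorer leaving group than phenoxide) should stay intact.

**Compound list**
1 | vanillin | COc1cc(C=O)ccc1O | starting material
2 | allyl bromide | C=CCBr | starting material
3 | 4-(allyloxy)-3-methoxybenzaldehyde | C=CCOc1ccc(C=O)cc1OC | intermediate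
4 | (trimethylsilyl)methanol | C[Si](C)(C)CO | starting material
5 | 1-(allyloxy)-4-{bis[(trimethylsilyl)methoxy]methyl}-2-methoxybenzene | C=CCOc1ccc(C(OC[Si](C)(C)C)OC[Si](C)(C)C)cc1OC | intermediate
6 | 1-(allyloxy)-4-{chloro[(trimethylsilyl)methoxy]methyl}-2-methoxybenzene, racemic | C=CCOc1ccc(C(Cl)OC[Si](C)(C)C)cc1OC | intermediate
7 | dimethyl (1-diazo-2-oxopropyl)phosphonate | CC(=O)C(=[N+]=[N-])P(=O)(OC)OC | starting material
8 | 1-(allyloxy)-4-ethynyl-2-methoxybenzene | C#Cc1ccc(OCC=C)c(OC)c1 | intermediate
9 | tert-butyl diazoacetate | CC(C)(C)OC(=O)C=[N+]=[N-] | starting material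
10 | tert-butyl 4-[4-(allyloxy)-3-methoxyphenyl]but-3-ynoate | CC(C)(C)OC(=O)CC#Cc1ccc(OCC=C)c(OC)c1 | intermediate
11 | tert-butyl (S)-4-[4-(allyloxy)-3-methoxyphenyl]buta-2,3-dienoate | CC(C)(C)OC(=O)[CH]=[C@@]=[CH]c1ccc(OCC=C)c(OC)c1 | intermediate
12 | carbonyl ylide, [4-(allyloxy)-3-methoxybenzylidene]oxonium methylide | C=CCOc1ccc(C=[O+][CH2-])cc1OC | intermediate
13 | tert-butyl (2R,3R,4E)-2-[4-(allyloxy)-3-methoxyphenyl]-4-[4-(allyloxy)-3-methoxybenzylidene]tetrahydrofuran-3-carboxylate | COc1cc(/C=C2/CO[C@@H](c3ccc(OCC=C)c(OC)c3)[C@@H]2C(=O)OC(C)(C)C)ccc1OCC=C | intermediate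
14 | {(2R,3S,4E)-2-[4-(allyloxy)-3-methoxyphenyl]-4-[4-(allyloxy)-3-methoxybenzylidene]tetrahydrofuran-3-yl}methanol | COc1cc(/C=C2/CO[C@@H](c3ccc(OCC=C)c(OC)c3)[C@@H]2CO)ccc1OCC=C | intermediate
15 | 4-hydroxybenzoic acid | O=C(O)c1ccc(O)cc1 | starting material
16 | allyl 4-(allyloxy)benzoate | C=CCOC(=O)c1ccc(OCC=C)cc1 | intermediate
17 | 4-(allyloxy)benzoic acid | C=CCOc1ccc(C(=O)O)cc1 | intermediate
18 | {(2R,3S,4E)-2-[4-(allyloxy)-3-methoxyphenyl]-4-[4-(allyloxy)-3-methoxybenzylidene]tetrahydrofuran-3-yl}methyl 4-(allyloxy)benzoate | COc1cc(/C=C2/CO[C@@H](c3ccc(OCC=C)c(OC)c3)[C@@H]2COC(=O)c2ccc(OCC=C)cc2)ccc1OCC=C | intermediate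
19 | agastenol | COc1cc(/C=C2/CO[C@@H](c3ccc(O)c(OC)c3)[C@@H]2COC(=O)c2ccc(O)cc2)ccc1O | target

**Step count**
Total: 11 steps. Longest linear sequence: 8 steps (steps 1, 4, 5, 6, 7, 8, 10, 11).

**Steps most likely to fail**

1. Step 7. The axis-to-centre relay may erode: fluoride can act as a base and racemise 11 before it reacts, or a stepwise zwitterionic closure can allow rotation about C3–C4, and the exo preference that gives trans C2 may be weak. Fallback (stereochemistry from a covalent resolving agent instead of the axis): setting out from 14 of insufficient enantiopurity, esterification with (S)-2-methoxy-2-phenylacetic acid (DCC, DMAP) should give the diastereomeric esters, the (S)-O-methylmandelate of 14 F1 and the (S)-O-methylmandelate of the enantiomer of 14 F2. These are separated by chromatography or crystallisation, and F1 is cleaved with LiAlH4 in THF at 0 °C, which returns to the route at 14.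

2. Step 6. The proton shift may stop short of full conversion, give too low a selectivity with the electron-rich aryl group, or be followed by slow racemisation of 11 by the catalyst. Fallback (centre-to-axis transfer from a resolved propargylic alcohol):
   - Setting out from 3, ethynylmagnesium bromide should give racemic 1-[4-(allyloxy)-3-methoxyphenyl]prop-2-yn-1-ol F3.
   - Immobilised Candida antarctica lipase B with vinyl acetate is expected, by the usual empirical rule for secondary alcohols, to acylate the (R) enantiomer to (R)-1-[4-(allyloxy)-3-methoxyphenyl]prop-2-yn-1-yl acetate F5 and leave (S)-1-[4-(allyloxy)-3-methoxyphenyl]prop-2-yn-1-ol F4.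
   - Methyl chloroformate and pyridine convert F4 into methyl (S)-1-[4-(allyloxy)-3-methoxyphenyl]prop-2-yn-1-yl carbonate F6.
   - Pd(PPh3)4 (cat.), CO (1 atm), MeOH–THF at rt should then give methyl (S)-4-[4-(allyloxy)-3-methoxyphenyl]buta-2,3-dienoate F7 by anti oxidative addition of zerovalent palladium and CO insertion with retention; the propargylic carbonate ionises far faster than the allyl aryl ether.
   - F7 takes the place of 11 in step 7 and should give methyl (2R,3R,4E)-2-[4-(allyloxy)-3-methoxyphenyl]-4-[4-(allyloxy)-3-methoxybenzylidene]tetrahydrofuran-3-carboxylate F8, whose LiAlH4 reduction returns to the route at 14.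

3. Step 11. Zerovalent palladium may also ionise the allylic C5–O1 bond or isomerise the benzylidene, and the electron-rich guaiacyl allyl ethers may cleave slowly. Fallback (isomerisation then hydrolysis, no π-allyl chemistry): setting out from 18, [Ir(cod)(PMePh2)2]PF6 activated with H2 in THF at rt should move the three allyl double bonds into conjugation and give the tris[(E)-prop-1-enyl] ether of agastenol F9. Its enol ethers are hydrolysed with HgCl2 and HgO in acetone–water at rt, which returns to the route at 19.

**Further compounds**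
F1 | step 7 | (S)-O-methylmandelate of 14 | COc1cc(/C=C2/CO[C@@H](c3ccc(OCC=C)c(OC)c3)[C@@H]2COC(=O)[C@@H](OC)c2ccccc2)ccc1OCC=C
F2 | step 7 | (S)-O-methylmandelate of the enantiomer of 14 | COc1cc(/C=C2/CO[C@H](c3ccc(OCC=C)c(OC)c3)[C@H]2COC(=O)[C@@H](OC)c2ccccc2)ccc1OCC=C
F3 | step 6 | racemic 1-[4-(allyloxy)-3-methoxyphenyl]prop-2-yn-1-ol | C#CC(O)c1ccc(OCC=C)c(OC)c1
F4 | step 6 | (S)-1-[4-(allyloxy)-3-methoxyphenyl]prop-2-yn-1-ol | C#C[C@H](O)c1ccc(OCC=C)c(OC)c1
F5 | step 6 | (R)-1-[4-(allyloxy)-3-methoxyphenyl]prop-2-yn-1-yl acetate | C#C[C@@H](OC(C)=O)c1ccc(OCC=C)c(OC)c1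
F6 | step 6 | methyl (S)-1-[4-(allyloxy)-3-methoxyphenyl]prop-2-yn-1-yl carbonate | C#C[C@H](OC(=O)OC)c1ccc(OCC=C)c(OC)c1
F7 | step 6 | methyl (S)-4-[4-(allyloxy)-3-methoxyphenyl]buta-2,3-dienoate | COC(=O)[CH]=[C@@]=[CH]c1ccc(OCC=C)c(OC)c1
F8 | step 6 | methyl (2R,3R,4E)-2-[4-(allyloxy)-3-methoxyphenyl]-4-[4-(allyloxy)-3-methoxybenzylidene]tetrahydrofuran-3-carboxylate | COc1cc(/C=C2/CO[C@@H](c3ccc(OCC=C)c(OC)c3)[C@@H]2C(=O)OC)ccc1OCC=C
F9 | step 11 | tris[(E)-prop-1-enyl] ether of agastenol | COc1cc(/C=C2/CO[C@@H](c3ccc(O/C=C/C)c(OC)c3)[C@@H]2COC(=O)c2ccc(O/C=C/C)cc2)ccc1O/C=C/C
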